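**Retrosynthetic overview**
1. Target 14 ⇒ enone 10 (forward: hydroxyl-directed α′-oxygenation sets C6) ⇒ achiral para-quinol 9 (forward: arm-selective 1,4-reduction sets C4).
2. 9 ⇒ phenolic lipid 7 + O2 (biomimetic ipso-oxygenation and dearomatisation at the alkylated carbon).
3. 7 ⇒ 4-iodophenol 5 + (Z)-diene 4 (B-alkyl Suzuki); 4 ⇒ phosphonium salt 1 + 9-decenal 2 (Z-selective Wittig).
4. Rings: the single six-membered carbocycle is never closed or opened. It enters as the benzene ring of 5, is dearomatised in step 3 and desymmetrised in steps 4 and 5.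

Assumption: the biogenesis is taken to be ipso-oxygenation of a polyketide-derived phenolic lipid to a para-quinol, then ene-reductase-type reduction of one enone arm and α-hydroxylation.
Assumption: (R)-DTBM-SEGPHOS is taken as the ligand enantiomer that gives (R)-10; if the first run shows the opposite sense, the (S)-ligand is used with no other change.

**Step 1**
Reactants: 1 heptyltriphenylphosphonium bromide; 2 9-decenal
Product: 4 (Z)-heptadeca-1,10-diene, via phosphorus ylide 3 (not isolated)
Conditions: NaN(SiMe3)2 (1.05 equiv), THF, 0 °C; then 2, −78 → 20 °C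
Reagents that add atoms: none
Why: Wittig olefination of a non-stabilised ylide with an aliphatic aldehyde under lithium-free conditions at −78 °C is kinetically cis-selective and gives the Z-alkene (typically ≥95:5), while the terminal alkene is inert.

**Step 2**
Reactants: 4 (Z)-heptadeca-1,10-diene; 5 4-iodophenol
Product: 7 4-[(Z)-heptadec-10-en-1-yl]phenol, via B-alkyl-9-borabicyclo[3.3.1]nonane 6 (not isolated)
Conditions: 9-BBN (1.05 equiv), THF, 0 → 20 °C; then 5, PdCl2(dppf) (3 mol %), K3PO4 (3 equiv), H2O, DMF, 50 °C
Reagents that add atoms: none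
Why: 9-BBN hydroborates the terminal alkene anti-Markovnikov about two orders of magnitude faster than the cis-1,2-disubstituted one, and the B-alkyl Suzuki–Miyaura coupling with the aryl iodide tolerates the free phenol (as phenoxide) and does not isomerise the Z-alkene.

**Step 3**
Reactants: 7 4-[(Z)-heptadec-10-en-1-yl]phenol
Product: 9 4-hydroxy-4-[(Z)-heptadec-10-en-1-yl]cyclohexa-2,5-dien-1-one, via para-peroxyquinol 8 (not isolated)
Conditions: O2 (1 atm), methylene blue (1 mol %), red LED, NaHCO3 (1 equiv), MeOH–CH2Cl2 3:1, −20 °C; then Me2S (3 equiv), −20 → 20 °C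
Reagents that add atoms: dioxygen O=O
Why: Biomimetic oxidative dearomatisation by photooxygenation: singlet oxygen adds para to the phenol(ate) oxygen several orders of magnitude faster than it undergoes the ene reaction with a cis-dialkyl alkene, and Me2S reduces the resulting hydroperoxide to the para-quinol, which is achiral because C4 carries two identical enone arms.

**Step 4**
Reactants: 9 4-hydroxy-4-[(Z)-heptadec-10-en-1-yl]cyclohexa-2,5-dien-1-one
Product: 10 (4R)-4-hydroxy-4-[(Z)-heptadec-10-en-1-yl]cyclohex-2-en-1-one
Conditions: Cu(OAc)2 (3 mol %), (R)-DTBM-SEGPHOS (3.3 mol %), (EtO)2MeSiH (1.1 equiv), t-BuOH (1.2 equiv), toluene, −40 °C; aq NH4Cl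
Reagents that add atoms: none
Why: Ligand-controlled copper hydride asymmetric conjugate reduction, used as an enantiotopic-group-selective desymmetrisation of a 4,4-disubstituted cyclohexadienone, saturates one of the two enone arms and thereby makes C4 stereogenic (R), while the isolated Z-alkene is inert to copper hydride and limiting the silane suppresses reduction of the second arm.

**Step 5**
Reactants: 10 (4R)-4-hydroxy-4-[(Z)-heptadec-10-en-1-yl]cyclohex-2-en-1-one
Product: 14 (4R,6S)-4,6-dihydroxy-4-[(Z)-heptadec-10-en-1-yl]cyclohex-2-en-1-one, via dilithium alkoxide dienolate 11 (not isolated), via triethylsilyl dienol ether 12 (not isolated), via 6-triethylsilyloxy ketone 13 (not isolated)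
Conditions: LiN(iPr)2 (2.1 equiv), THF, −78 °C; Et3SiCl (1.05 equiv), −78 °C; AcOH (1.05 equiv), pentane, filter; VO(acac)2 (5 mol %), t-BuOOH (1.2 equiv), CH2Cl2, 0 °C; HF·pyridine, pyridine, THF, 0 °C
Reagents that add atoms: tert-butyl hydroperoxide CC(C)(C)OO
Why: Proposed new method: LiN(iPr)2 removes the hydroxyl proton and then the only enolisable hydrogen (C6–H), Et3SiCl silylates the enolate oxygen faster than the hindered tertiary lithium alkoxide, and the free pseudoaxial C4–OH of 12 then binds the vanadium tert-butylperoxide and delivers oxygen to the electron-rich C6=C1 enol ether on its own face (1,3-syn, the geometry of hydroxyl-directed VO(acac)2/t-BuOOH epoxidation of cyclohex-3-enol), silyl migration gives 13 and fluoride frees the cis-diol, so C6 is set S by substrate direction while the remote Z-alkene has no directing group and is not touched; the closest known reaction types are the Rubottom oxidation and Sharpless-type hydroxyl-directed vanadium epoxidation.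

**Compound list**
1 | heptyltriphenylphosphonium bromide | CCCCCCC[P+](c1ccccc1)(c1ccccc1)c1ccccc1.[Br-] | starting material
2 | 9-decenal | C=CCCCCCCCC=O | starting material
3 | heptylidenetriphenylphosphorane (ylide) | CCCCCCC=P(c1ccccc1)(c1ccccc1)c1ccccc1 | intermediate
4 | (Z)-heptadeca-1,10-diene | C=CCCCCCCC/C=C\CCCCCC | intermediate
5 | 4-iodophenol | Oc1ccc(I)cc1 | starting material
6 | 9-[(Z)-heptadec-10-en-1-yl]-9-borabicyclo[3.3.1]nonane | CCCCCC/C=C\CCCCCCCCCB1C2CCCC1CCC2 | intermediate
7 | 4-[(Z)-heptadec-10-en-1-yl]phenol | CCCCCC/C=C\CCCCCCCCCc1ccc(O)cc1 | intermediate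
8 | 4-hydroperoxy-4-[(Z)-heptadec-10-en-1-yl]cyclohexa-2,5-dien-1-one (achiral) | CCCCCC/C=C\CCCCCCCCCC1(OO)C=CC(=O)C=C1 | intermediate
9 | 4-hydroxy-4-[(Z)-heptadec-10-en-1-yl]cyclohexa-2,5-dien-1-one (achiral) | CCCCCC/C=C\CCCCCCCCCC1(O)C=CC(=O)C=C1 | intermediate
10 | (4R)-4-hydroxy-4-[(Z)-heptadec-10-en-1-yl]cyclohex-2-en-1-one | CCCCCC/C=C\CCCCCCCCC[C@]1(O)C=CC(=O)CC1 | intermediate
11 | dilithium (4R)-4-[(Z)-heptadec-10-en-1-yl]cyclohexa-1,5-diene-1,4-bis(olate) | CCCCCC/C=C\CCCCCCCCC[C@]1([O-])C=CC([O-])=CC1.[Li+].[Li+] | intermediate
12 | (1R)-1-[(Z)-heptadec-10-en-1-yl]-4-(triethylsilyloxy)cyclohexa-2,4-dien-1-ol | CCCCCC/C=C\CCCCCCCCC[C@]1(O)C=CC(O[Si](CC)(CC)CC)=CC1 | intermediate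
13 | (4R,6S)-4-hydroxy-4-[(Z)-heptadec-10-en-1-yl]-6-(triethylsilyloxy)cyclohex-2-en-1-one | CCCCCC/C=C\CCCCCCCCC[C@]1(O)C=CC(=O)[C@@H](O[Si](CC)(CC)CC)C1 | intermediate
14 | (4R,6S)-4,6-dihydroxy-4-[(Z)-heptadec-10-en-1-yl]cyclohex-2-en-1-one (4-OH and 6-OH cis) | CCCCCC/C=C\CCCCCCCCC[C@]1(O)C=CC(=O)[C@@H](O)C1 | target

**Step count and risks**
Total step count: 5. Longest linear sequence: 5 (from 1 or 2 to 14).

The three steps most likely to fail are, in order, step 5, step 4 and step 3.

Step 5 is the weakest. The mono-silylation must spare the tertiary alkoxide, the vanadium peroxide must choose the enol ether over the allylic C2=C3 bond of the silyloxydiene, and the cis/trans ratio at C6 rests on the directing effect. The fallback sets out from 10 and gives up kinetic direction for thermodynamic templating. The dilithio species 11 is hydroxylated directly with 2-(phenylsulfonyl)-3-phenyloxaziridine (THF, −78 °C, AcOH quench). This gives 14 mixed with its C6 epimer (4R,6R)-4,6-dihydroxy-4-[(Z)-heptadec-10-en-1-yl]cyclohex-2-en-1-one F1. The mixture is stirred with PhB(OH)2 and Et3N in toluene over molecular sieves; C6 epimerises through the enol, and only the cis-1,3-diol can close the six-membered boronate, so the material drains into the cyclic phenylboronate of 14 F2. Exchange with pinacol then releases the diol, and the fallback comes back to the route at 14.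

Step 4 may give low enantioselectivity with the free tertiary hydroxyl, or over-reduce the second enone arm. The fallback sets out from 9 and replaces metal hydride catalysis by biocatalysis. A flavin-dependent ene-reductase of the Old Yellow Enzyme family (YqjM or OPR3 variants, screened for the R product) is used with NADP+, glucose and glucose dehydrogenase in phosphate buffer. Hydroxypropyl-β-cyclodextrin or 15 % DMSO carries the lipid. The enzyme stops at the mono-reduced enone, and the fallback comes back at 10; no new compound arises (F0).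

Step 3 may lose material to the singlet-oxygen ene reaction at the Z-alkene or to base-induced self-epoxidation of the peroxyquinol. The fallback sets out from 7 and replaces the dioxygen pathway by a two-electron hypervalent iodine oxidation. PhI(OAc)2 (1.1 equiv) in MeCN–H2O 3:1 at 0 °C oxidises the phenol, and water is captured at the para carbon. This does not touch an isolated alkene, and the fallback comes back at 9; no new compound arises (F0).

**Further compounds**
F1 | step 5 | (4R,6R)-4,6-dihydroxy-4-[(Z)-heptadec-10-en-1-yl]cyclohex-2-en-1-one | CCCCCC/C=C\CCCCCCCCC[C@]1(O)C=CC(=O)[C@H](O)C1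
F2 | step 5 | cyclic phenylboronate of 14 (O4,O6-bridged 2,4-dioxa-3-borabicyclo[3.3.1]nonenone, configuration as in 14) | CCCCCC/C=C\CCCCCCCCC[C@]1(OB(c2ccccc2)O3)C=CC(=O)[C@@H]3C1
F0 | step 4 | none | none
F0 | step 3 | none | none
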